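The route rests on disconnecting the C5–C6 bond of the (E)-8-methylnon-6-enoyl chain on ring A: the sp3–sp2 junction between the four-methylene tether (C2–C5) and the E-configured C6=C7 alkene that carries the isopropyl group. A B-alkyl Suzuki–Miyaura coupling forges this bond in one operation: a terminal alkene is hydroborated with 9-BBN-H and the resulting alkylborane is joined under palladium catalysis to (E)-1-bromo-3-methylbut-1-ene, whose geometry is transferred unchanged. The substrate for this step is the complete 5,5'-linked biaryl with both phenols masked as MOM ethers, the saturated 8-methylnonanamide arm on ring B and a pent-4-enamide arm on ring A. Acidic methanolysis finishes the synthesis.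

Key step: step 9

Assumption: NBS is taken to substitute free-phenol dihydrocapsaicin at C5, ortho to the hydroxyl, which is the usual site for a free guaiacol whose para position is blocked.
Remark: both MOM ethers are installed on the two monomers before the biaryl bond is made, so the coupling substrate arrives fully protected. The two secondary amide N–H bonds stay free and are covered by excess 9-BBN-H.
Remark: 3-methylbut-1-yne and the alkenyl bromide are volatile and should be handled cold and as solutions.

Step 1
Reactants: 1 dihydrocapsaicin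
Product: 2 N-(3-bromo-4-hydroxy-5-methoxybenzyl)-8-methylnonanamide (5-bromodihydrocapsaicin)
Conditions: NBS, MeCN, 0 °C
Reagents that add atoms: N-bromosuccinimide, O=C1CCC(=O)N1Br
Why: Electrophilic aromatic bromination, in which the free phenol should steer bromine to its only open ortho position (C5) because the para position carries the benzylic carbon and the saturated amide arm offers no competing site.

Step 2
Reactants: 2 N-(3-bromo-4-hydroxy-5-methoxybenzyl)-8-methylnonanamide
Product: 3 N-[3-bromo-5-methoxy-4-(methoxymethoxy)benzyl]-8-methylnonanamide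
Conditions: MOMCl, K2CO3, DMF, 0 °C to rt
Reagents that add atoms: chloromethyl methyl ether, COCCl
Why: Williamson-type O-alkylation (MOM protection), in which carbonate deprotonates only the acidic ortho-bromophenol and leaves the amide N–H alone.

Step 3
Reactants: 4 5-bromovanillin
Product: 5 3-bromo-5-methoxy-4-(methoxymethoxy)benzaldehyde
Conditions: MOMCl, K2CO3, DMF, 0 °C to rt
Reagents that add atoms: chloromethyl methyl ether, COCCl
Why: Williamson-type MOM protection of the phenoxide under a mild base that does not affect the aldehyde.

Step 4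
Reactants: 5 3-bromo-5-methoxy-4-(methoxymethoxy)benzaldehyde
Product: 6 3-methoxy-4-(methoxymethoxy)-5-(4,4,5,5-tetramethyl-1,3,2-dioxaborolan-2-yl)benzaldehyde
Conditions: B2pin2, PdCl2(dppf), KOAc, 1,4-dioxane, 90 °C
Reagents that add atoms: bis(pinacolato)diboron, CC1(C)OB(OC1(C)C)B1OC(C)(C)C(C)(C)O1
Why: Miyaura borylation, in which the electron-poor aryl bromide should add readily to zerovalent palladium and KOAc is too weak a base to start biaryl homocoupling or harm the aldehyde.

Step 5
Reactants: 3 N-[3-bromo-5-methoxy-4-(methoxymethoxy)benzyl]-8-methylnonanamide, 6 3-methoxy-4-(methoxymethoxy)-5-(4,4,5,5-tetramethyl-1,3,2-dioxaborolan-2-yl)benzaldehyde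
Product: 7 N-{[5'-formyl-3,3'-dimethoxy-2,2'-bis(methoxymethoxy)biphenyl-5-yl]methyl}-8-methylnonanamide (bis-MOM biaryl aldehyde; formyl on ring A, amide arm on ring B)
Conditions: Pd(OAc)2, SPhos, K3PO4, toluene/H2O, 90 °C
Reagents that add atoms: none
Why: Suzuki–Miyaura biaryl coupling, for which an SPhos-ligated palladium catalyst should cope with one ortho alkoxy group on each partner, while the aldehyde, MOM ethers and secondary amide are inert to aqueous phosphate.

Step 6
Reactants: 7 bis-MOM biaryl aldehyde
Product: 9 N-{[5'-(aminomethyl)-3,3'-dimethoxy-2,2'-bis(methoxymethoxy)biphenyl-5-yl]methyl}-8-methylnonanamide, via aldoxime 8 (not isolated)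
Conditions: NH2OH (50% aq.), EtOH, rt; then NH3 (7 M in MeOH), Raney Ni, H2 (4 bar), rt
Reagents that add atoms: hydroxylamine, NO
Why: Oxime condensation followed by catalytic hydrogenation of the oxime to the primary amine, in which ammonia should suppress secondary-amine formation and Raney Ni at room temperature should leave MOM ethers, amide and biaryl intact.

Step 7
Reactants: 9 biaryl benzylic amine, 10 pent-4-enoic acid
Product: 11 N-{[3,3'-dimethoxy-2,2'-bis(methoxymethoxy)-5'-[(pent-4-enamido)methyl]biphenyl-5-yl]methyl}-8-methylnonanamide (bis-MOM biaryl with the pent-4-enamide arm on ring A and the 8-methylnonanamide arm on ring B)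
Conditions: DIC, HOBt (cat.), CH2Cl2, 0 °C to rt
Reagents that add atoms: none
Why: Carbodiimide amide coupling through the HOBt active ester, in which the primary benzylic amine is the only competent nucleophile since the other nitrogen is already an amide.

Step 8
Reactants: 12 3-methylbut-1-yne
Product: 14 (E)-1-bromo-3-methylbut-1-ene, via alkenylzirconocene chloride 13 (not isolated)
Conditions: Cp2Zr(H)Cl, CH2Cl2, 0 °C to rt; then NBS, 0 °C
Reagents that add atoms: N-bromosuccinimide, O=C1CCC(=O)N1Br
Why: Hydrozirconation–bromination, in which syn addition of Zr–H places zirconium on the terminal carbon to give the E-alkenylzirconocene and NBS cleaves the Zr–C bond with retention, fixing the E geometry.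

Step 9
Reactants: 11 bis-MOM biaryl with pent-4-enamide arm, 14 (E)-1-bromo-3-methylbut-1-ene
Product: 16 bis-MOM ether of 6'',7''-dihydro-5',5'''-dicapsaicin, via B-alkyl-9-BBN adduct 15 (not isolated)
Conditions: 9-BBN-H (excess), THF, 0 °C to rt; then aq. Cs2CO3, 14, PdCl2(dppf), AsPh3, DMF, rt to 45 °C
Reagents that add atoms: none
Why: 9-BBN-H adds across the only C=C bond of 11 in a four-centre syn addition that places boron on the terminal carbon C5 (steric demand of the bicyclic borane) to give 15; zerovalent palladium then inserts into the C–Br bond of 14, the base-activated borate passes its primary alkyl group to divalent palladium, and reductive elimination forms C5–C6. The closest known reaction type is the B-alkyl Suzuki–Miyaura coupling of a 9-BBN alkylborane with an alkenyl bromide, an established sp3–sp2 coupling that tolerates amides and acetals. No ring is closed and no stereocentre is created; the only stereochemical element, the E geometry of C6=C7, comes from 14 and should be retained because oxidative addition and reductive elimination at an alkenyl carbon both proceed with retention. The step needs site selectivity in the hydroboration, which is secured because the arm on ring B is saturated and 14 is added only after hydroboration is complete and surplus B–H has been quenched by the aqueous base. It also needs coupling to outrun β-hydride elimination of the alkylpalladium intermediate, which the wide-bite-angle dppf ligand favours, while the MOM ethers keep the phenols from consuming borane and the excess 9-BBN-H allows for the two amide N–H bonds. The five-carbon acyl arm and the five-carbon bromide together give exactly the 8-methylnon-6-enoyl chain, so the chain length is fixed by the anti-Markovnikov regiochemistry.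

Step 10
Reactants: 16 bis-MOM ether of 6'',7''-dihydro-5',5'''-dicapsaicin
Product: 17 6'',7''-dihydro-5',5'''-dicapsaicin
Conditions: HCl (2 M), MeOH/THF, rt to 40 °C
Reagents that add atoms: none
Why: Acid-catalysed acetal exchange (MOM cleavage) with methanol, under which the isolated E-alkene, both amides and the aryl methyl ethers should remain untouched.

Compound list
1 | dihydrocapsaicin, N-(4-hydroxy-3-methoxybenzyl)-8-methylnonanamide | COc1cc(CNC(=O)CCCCCCC(C)C)ccc1O | starting material
2 | N-(3-bromo-4-hydroxy-5-methoxybenzyl)-8-methylnonanamide (5-bromodihydrocapsaicin) | COc1cc(CNC(=O)CCCCCCC(C)C)cc(Br)c1O | intermediate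
3 | N-[3-bromo-5-methoxy-4-(methoxymethoxy)benzyl]-8-methylnonanamide | COCOc1c(Br)cc(CNC(=O)CCCCCCC(C)C)cc1OC | intermediate
4 | 5-bromovanillin (3-bromo-4-hydroxy-5-methoxybenzaldehyde) | COc1cc(C=O)cc(Br)c1O | starting material
5 | 3-bromo-5-methoxy-4-(methoxymethoxy)benzaldehyde | COCOc1c(Br)cc(C=O)cc1OC | intermediate
6 | 3-methoxy-4-(methoxymethoxy)-5-(4,4,5,5-tetramethyl-1,3,2-dioxaborolan-2-yl)benzaldehyde | COCOc1c(OC)cc(C=O)cc1B1OC(C)(C)C(C)(C)O1 | intermediate
7 | N-{[5'-formyl-3,3'-dimethoxy-2,2'-bis(methoxymethoxy)biphenyl-5-yl]methyl}-8-methylnonanamide (bis-MOM biaryl aldehyde) | COCOc1c(OC)cc(C=O)cc1-c1cc(CNC(=O)CCCCCCC(C)C)cc(OC)c1OCOC | intermediate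
8 | aldoxime of 7 (E isomer drawn; the geometry is of no consequence) | COCOc1c(OC)cc(/C=N/O)cc1-c1cc(CNC(=O)CCCCCCC(C)C)cc(OC)c1OCOC | intermediate (not isolated)
9 | N-{[5'-(aminomethyl)-3,3'-dimethoxy-2,2'-bis(methoxymethoxy)biphenyl-5-yl]methyl}-8-methylnonanamide | COCOc1c(OC)cc(CN)cc1-c1cc(CNC(=O)CCCCCCC(C)C)cc(OC)c1OCOC | intermediate
10 | pent-4-enoic acid | C=CCCC(=O)O | starting material
11 | N-{[3,3'-dimethoxy-2,2'-bis(methoxymethoxy)-5'-[(pent-4-enamido)methyl]biphenyl-5-yl]methyl}-8-methylnonanamide (substrate of the key step) | C=CCCC(=O)NCc1cc(OC)c(OCOC)c(-c2cc(CNC(=O)CCCCCCC(C)C)cc(OC)c2OCOC)c1 | intermediate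
12 | 3-methylbut-1-yne | CC(C)C#C | starting material
13 | (E)-(3-methylbut-1-enyl)zirconocene chloride (cyclopentadienyl rings drawn sigma-bonded) | CC(C)/C=C/[Zr](Cl)(C1C=CC=C1)C1C=CC=C1 | intermediate (not isolated)
14 | (E)-1-bromo-3-methylbut-1-ene | CC(C)/C=C/Br | intermediate
15 | B-alkyl-9-BBN adduct of 11 (9-borabicyclo[3.3.1]nonan-9-yl group on C5 of the pentanamide arm on ring A) | O=C(CCCCB1C2CCCC1CCC2)NCc1cc(OC)c(OCOC)c(-c2cc(CNC(=O)CCCCCCC(C)C)cc(OC)c2OCOC)c1 | intermediate (not isolated)
16 | bis-MOM ether of 6'',7''-dihydro-5',5'''-dicapsaicin (E alkene) | COCOc1c(OC)cc(CNC(=O)CCCC/C=C/C(C)C)cc1-c1cc(CNC(=O)CCCCCCC(C)C)cc(OC)c1OCOC | intermediate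
17 | 6'',7''-dihydro-5',5'''-dicapsaicin (E alkene) | COc1cc(CNC(=O)CCCC/C=C/C(C)C)cc(-c2cc(CNC(=O)CCCCCCC(C)C)cc(OC)c2O)c1O | target

Total step count: 10
Longest linear sequence: 7 steps (steps 1, 2, 5, 6, 7, 9, 10 from dihydrocapsaicin; the branch from 5-bromovanillin through steps 3, 4, 5, 6, 7, 9, 10 is equally long)

Steps most likely to fail

Step 9. The amide N–H bonds and carbonyl groups may bind or consume the borane so that hydroboration stalls, or the alkylpalladium intermediate may undergo β-hydride elimination or the alkylborane may protodeboronate before transmetalation. The fallback forms the amide bond last instead of the C5–C6 bond and sets out from amine 9. Purchased (E)-8-methylnon-6-enoic acid would be converted with oxalyl chloride and catalytic DMF in CH2Cl2 into (E)-8-methylnon-6-enoyl chloride F1. F1 would acylate 9 under Schotten–Baumann conditions (aq. NaHCO3/CH2Cl2), and the route is rejoined at 16 with the E alkene already in place.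

Step 5. Protodeboronation of the ortho-alkoxy boronate may outpace the slow oxidative addition of the electron-rich bromide, and the ortho substituents on both partners slow transmetalation. The fallback reverses the polarity of the partners and sets out from 3. Miyaura borylation (B2pin2, PdCl2(dppf), KOAc, 1,4-dioxane, 90 °C) would give N-[3-methoxy-4-(methoxymethoxy)-5-(4,4,5,5-tetramethyl-1,3,2-dioxaborolan-2-yl)benzyl]-8-methylnonanamide F2. F2 would be coupled with the electron-poor, quickly inserting bromide 5 (PdCl2(dppf), K2CO3, 1,4-dioxane/H2O, 85 °C), and the route is rejoined at 7.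

Step 6. The newly formed benzylic amine may condense with the imine that has not yet been reduced and lead to over-alkylation to a secondary amine, or the hydrogenation may stall on the hindered biaryl. The fallback brings the nitrogen in as azide and sets out from 7. NaBH4 in MeOH at 0 °C would give the benzylic alcohol N-{[5'-(hydroxymethyl)-3,3'-dimethoxy-2,2'-bis(methoxymethoxy)biphenyl-5-yl]methyl}-8-methylnonanamide F3. DPPA and DBU in toluene would convert this electron-rich benzylic alcohol into the benzylic azide N-{[5'-(azidomethyl)-3,3'-dimethoxy-2,2'-bis(methoxymethoxy)biphenyl-5-yl]methyl}-8-methylnonanamide F4. Staudinger reduction (PPh3, THF/H2O, 50 °C) would then give the amine, and the route is rejoined at 9.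

Further compounds
F1 | step 9 | (E)-8-methylnon-6-enoyl chloride | CC(C)/C=C/CCCCC(=O)Cl
F2 | step 5 | N-[3-methoxy-4-(methoxymethoxy)-5-(4,4,5,5-tetramethyl-1,3,2-dioxaborolan-2-yl)benzyl]-8-methylnonanamide | COCOc1c(OC)cc(CNC(=O)CCCCCCC(C)C)cc1B1OC(C)(C)C(C)(C)O1
F3 | step 6 | N-{[5'-(hydroxymethyl)-3,3'-dimethoxy-2,2'-bis(methoxymethoxy)biphenyl-5-yl]methyl}-8-methylnonanamide | COCOc1c(OC)cc(CO)cc1-c1cc(CNC(=O)CCCCCCC(C)C)cc(OC)c1OCOC
F4 | step 6 | N-{[5'-(azidomethyl)-3,3'-dimethoxy-2,2'-bis(methoxymethoxy)biphenyl-5-yl]methyl}-8-methylnonanamide | COCOc1c(OC)cc(CN=[N+]=[N-])cc1-c1cc(CNC(=O)CCCCCCC(C)C)cc(OC)c1OCOC
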